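**Retrosynthetic overview**
- Prinsepiol ⇐ its dibenzyl ether ⇐ (lactone C=O → CH2) a bicyclic γ-lactone with C9 at the ester level. All four stereocentres are already in place in that lactone.
- Bicyclic lactone ⇐ one SmI2 operation on an acyclic α-keto ester/α-hydroxy ketone. Pinacol coupling makes C8–C8' and closes ring O/C7/C8/C8'/C9' first. The C7'–OH is then acylated by C9 and closes ring O/C9/C8/C8'/C7'.
- Enabling feature: the bond shared by the two tetrahydrofuran rings joins two tertiary carbinol carbons (C8, C8') as a cis-1,2-diol, which is a pinacol retron. The C7' oxygen stands γ to C9 across that bond, so C–C coupling creates a γ-hydroxy ester that must lactonise.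
- Acyclic precursor ⇐ double ozonolysis of a bis(1,1-disubstituted alkene) ether ⇐ head-to-tail O-alkylation (C7–O–C9') of two copies of one enantiopure Morita–Baylis–Hillman monomer. That monomer supplies C7 and C7' (both R).

Key step: step 8

Remark: atoms are named by lignan numbering (C7/C7' = ArCH–O, C8/C8' = ring-fusion C–OH, C9/C9' = OCH2; unprimed = the half that carries the ester). "Aryl" in the Why lines means 4-(benzyloxy)-3-methoxyphenyl.

Step 1
Reactants: 1 4-(benzyloxy)-3-methoxybenzaldehyde; 2 1,1,1,3,3,3-hexafluoropropan-2-yl acrylate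
Product: 4 methyl (R)-2-{[4-(benzyloxy)-3-methoxyphenyl](hydroxy)methyl}prop-2-enoate, via hexafluoroisopropyl ester 3 (not isolated)
Conditions: β-isocupreidine (10 mol%), DMF, −55 °C; crude 3, then MeOH, Et3N (cat.), rt
Reagents that add atoms: methanol, CO
Why: Enantioselective Morita–Baylis–Hillman reaction in which the quinuclidine nitrogen adds to the activated acrylate and the catalyst's phenolic OH hydrogen-bonds the aldolate, so that the betaine leading to the (R)-carbinol collapses fastest, after which base-catalysed transesterification exchanges the labile fluorinated ester without touching the stereocentre.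

Step 2
Reactants: 4 methyl (R)-2-{[4-(benzyloxy)-3-methoxyphenyl](hydroxy)methyl}prop-2-enoate
Product: 5 methyl (R)-2-{[4-(benzyloxy)-3-methoxyphenyl][(tert-butyldimethylsilyl)oxy]methyl}prop-2-enoate
Conditions: TBSCl, imidazole, DMF, rt
Reagents that add atoms: tert-butyldimethylsilyl chloride, C[Si](C)(Cl)C(C)(C)C
Why: Imidazole-promoted silylation of a secondary alcohol masks the oxygen that later becomes the C7' oxygen, and the stereocentre is not involved.

Step 3
Reactants: 5 methyl (R)-2-{[4-(benzyloxy)-3-methoxyphenyl][(tert-butyldimethylsilyl)oxy]methyl}prop-2-enoate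
Product: 6 (R)-2-{[4-(benzyloxy)-3-methoxyphenyl][(tert-butyldimethylsilyl)oxy]methyl}prop-2-en-1-ol
Conditions: DIBAL-H (2.5 equiv), CH2Cl2, −78 → 0 °C; aq Rochelle salt
Reagents that add atoms: none
Why: 1,2-Reduction of the α,β-unsaturated ester by DIBAL-H gives the primary allylic alcohol (future C9') and leaves the silyl and benzyl ethers untouched.

Step 4
Reactants: 6 (R)-2-{[4-(benzyloxy)-3-methoxyphenyl][(tert-butyldimethylsilyl)oxy]methyl}prop-2-en-1-ol
Product: 7 (R)-{[1-[4-(benzyloxy)-3-methoxyphenyl]-2-(bromomethyl)prop-2-en-1-yl]oxy}(tert-butyl)dimethylsilane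
Conditions: CBr4, PPh3, CH2Cl2, 0 °C
Reagents that add atoms: carbon tetrabromide, BrC(Br)(Br)Br
Why: Appel reaction under neutral conditions, in which SN2 and SN2' displacement lead to the same 2-substituted allyl bromide, so regiochemistry is no issue.

Step 5
Reactants: 4 methyl (R)-2-{[4-(benzyloxy)-3-methoxyphenyl](hydroxy)methyl}prop-2-enoate; 7 (R)-{[1-[4-(benzyloxy)-3-methoxyphenyl]-2-(bromomethyl)prop-2-en-1-yl]oxy}(tert-butyl)dimethylsilane
Product: 8 methyl 2-{(R)-[4-(benzyloxy)-3-methoxyphenyl][(2-{(R)-[4-(benzyloxy)-3-methoxyphenyl][(tert-butyldimethylsilyl)oxy]methyl}prop-2-en-1-yl)oxy]methyl}prop-2-enoate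
Conditions: Ag2O (1.5 equiv), 7 (1.3 equiv), 4 Å MS, CH2Cl2, dark, rt → 40 °C
Reagents that add atoms: none
Why: Silver(I)-oxide-promoted Williamson etherification activates the allylic bromide by halide abstraction under non-basic conditions, so the acrylate of 4 is not attacked and C7 keeps its configuration because only its O–H bond is broken.

Step 6
Reactants: 8 the silyl-protected diene ether ester
Product: 9 methyl 2-{(R)-[4-(benzyloxy)-3-methoxyphenyl][(2-{(R)-[4-(benzyloxy)-3-methoxyphenyl](hydroxy)methyl}prop-2-en-1-yl)oxy]methyl}prop-2-enoate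
Conditions: TBAF, AcOH (1:1), THF, 0 °C → rt
Reagents that add atoms: none
Why: Fluoride-induced desilylation, buffered with acetic acid so that no free alkoxide can add to the acrylate or cleave the ester.

Step 7
Reactants: 9 the diene ether alcohol
Product: 10 methyl (3R)-3-[4-(benzyloxy)-3-methoxyphenyl]-3-{(3R)-3-[4-(benzyloxy)-3-methoxyphenyl]-3-hydroxy-2-oxopropoxy}-2-oxopropanoate
Conditions: O3, CH2Cl2, −78 °C (Sudan Red end point); Me2S, −78 °C → rt; aqueous wash, azeotropic drying, used crude
Reagents that add atoms: ozone, [O-][O+]=O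
Why: Ozonolysis with reductive work-up cleaves both 1,1-disubstituted alkenes (faster than the arenes when stopped at the indicator end point) to the ketone and the α-keto ester under neutral conditions that leave the two enolisable benzylic stereocentres untouched.

Step 8
Reactants: 10 methyl (3R)-3-[4-(benzyloxy)-3-methoxyphenyl]-3-{(3R)-3-[4-(benzyloxy)-3-methoxyphenyl]-3-hydroxy-2-oxopropoxy}-2-oxopropanoate
Product: 12 (3R,3aS,6R,6aS)-3,6-bis[4-(benzyloxy)-3-methoxyphenyl]-3a,6a-dihydroxytetrahydro-1H,3H-furo[3,4-c]furan-1-one, via tetrahydrofuran triol ester 11 (not isolated)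
Conditions: 10 added slowly to SmI2 (3 equiv, 0.1 M in THF), final 0.01 M, −78 → 0 °C; aq NH4Cl/Na2S2O3
Reagents that add atoms: none
Why: SmI2 reduces the α-keto ester carbonyl (C8, the most easily reduced group) and the Sm(III)-activated α-hydroxy ketone (C8') to ketyls that couple C8–C8' by a 5-exo-trig closure of ring O/C7/C8/C8'/C9' to give the samarium diolate of 11, whose C7' oxygen, now γ to the ester and cis to it, attacks C9 in a 5-exo-trig acyl substitution that expels methoxide and closes ring O/C9/C8/C8'/C7' as the γ-lactone. The closest known reaction types are the SmI2 intramolecular pinacol coupling of α-alkoxy 1,5-dicarbonyl compounds to cis-diols, the low-valent-metal cross-pinacol coupling of α-keto esters with ketones, and the lactonisation that follows SmI2 couplings which create a γ-oxido ester. The cis relation of the two new carbinol centres follows from Sm(III) bridging both ketyl oxygens and from the strain of a trans-fused alternative. C8' is controlled by a Cram chelate in which Sm(III) ties the free C7'–OH to the C8' oxygen, so that C8 arrives on the face of C7'–H, anti to the aryl group. C8 is controlled by allylic 1,3-strain in the planar ester-chelated ketyl, which places C7–H beside the ester carbon and the aryl group beside the small ketyl oxygen, and both elements favour the same (8S,8'S) diol with both aryl groups exo. The selectivity needed is coupling ahead of reductive loss of the α-oxygen substituents or plain ketone reduction, which the poor leaving groups (alkoxide, hydroxide), the absence of an added proton source or HMPA, low temperature and high dilution should secure, while only the cis-diol can lactonise.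

Step 9
Reactants: 12 the bicyclic dihydroxy γ-lactone
Product: 13 (3R,3aS,6R,6aS)-3,6-bis[4-(benzyloxy)-3-methoxyphenyl]tetrahydro-1H,3H-furo[3,4-c]furan-1,3a,6a-triol (lactol, mixture of anomers at C1 of the ring system)
Conditions: DIBAL-H (4 equiv), CH2Cl2, −78 °C; aq Rochelle salt
Reagents that add atoms: none
Why: Partial reduction of a γ-lactone with DIBAL-H at low temperature stops at the aluminium hemiacetal, which gives the lactol on work-up, and the extra equivalents are consumed by the two tertiary OH groups.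

Step 10
Reactants: 13 the bicyclic lactol
Product: 14 (3R,3aS,6R,6aS)-3,6-bis[4-(benzyloxy)-3-methoxyphenyl]tetrahydro-1H,3H-furo[3,4-c]furan-3a,6a-diol (di-O-benzylprinsepiol)
Conditions: Et3SiH (5 equiv), BF3·OEt2 (2 equiv), CH2Cl2, −78 → −30 °C; aq NaHCO3
Reagents that add atoms: none
Why: Ionic reduction of a lactol, in which BF3 ionises the anomeric OH to the cyclic oxocarbenium ion and triethylsilane reduces it to the CH2–O unit, while the low temperature should keep the benzylic C–O bonds closed (their exo,exo arrangement is in any case the thermodynamic one).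

Step 11
Reactants: 14 di-O-benzylprinsepiol
Product: 15 prinsepiol, (3R,3aS,6R,6aS)-3,6-bis(4-hydroxy-3-methoxyphenyl)tetrahydro-1H,3H-furo[3,4-c]furan-3a,6a-diol
Conditions: H2 (1 atm), 10% Pd/C, EtOAc, rt, stopped after uptake of 2 equiv H2
Reagents that add atoms: none
Why: In catalytic hydrogenolysis the aryl benzyl ethers are cleaved much faster than the hindered ring benzylic C–O bonds, so a controlled hydrogen uptake should give the free bisphenol with all four stereocentres unchanged.

**Compound list**
1 | 4-(benzyloxy)-3-methoxybenzaldehyde | O=Cc1ccc(OCc2ccccc2)c(OC)c1 | starting material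
2 | 1,1,1,3,3,3-hexafluoropropan-2-yl acrylate | C=CC(=O)OC(C(F)(F)F)C(F)(F)F | starting material
3 | 1,1,1,3,3,3-hexafluoropropan-2-yl (R)-2-{[4-(benzyloxy)-3-methoxyphenyl](hydroxy)methyl}prop-2-enoate | C=C(C(=O)OC(C(F)(F)F)C(F)(F)F)[C@H](O)c1ccc(OCc2ccccc2)c(OC)c1 | intermediate
4 | methyl (R)-2-{[4-(benzyloxy)-3-methoxyphenyl](hydroxy)methyl}prop-2-enoate | C=C(C(=O)OC)[C@H](O)c1ccc(OCc2ccccc2)c(OC)c1 | intermediate
5 | methyl (R)-2-{[4-(benzyloxy)-3-methoxyphenyl][(tert-butyldimethylsilyl)oxy]methyl}prop-2-enoate | C=C(C(=O)OC)[C@H](O[Si](C)(C)C(C)(C)C)c1ccc(OCc2ccccc2)c(OC)c1 | intermediate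
6 | (R)-2-{[4-(benzyloxy)-3-methoxyphenyl][(tert-butyldimethylsilyl)oxy]methyl}prop-2-en-1-ol | C=C(CO)[C@H](O[Si](C)(C)C(C)(C)C)c1ccc(OCc2ccccc2)c(OC)c1 | intermediate
7 | (R)-{[1-[4-(benzyloxy)-3-methoxyphenyl]-2-(bromomethyl)prop-2-en-1-yl]oxy}(tert-butyl)dimethylsilane | C=C(CBr)[C@H](O[Si](C)(C)C(C)(C)C)c1ccc(OCc2ccccc2)c(OC)c1 | intermediate
8 | (R,R)-head-to-tail diene ether, C7' oxygen as TBS ether, C9 as methyl acrylate ester | C=C(CO[C@@H](C(=C)C(=O)OC)c1ccc(OCc2ccccc2)c(OC)c1)[C@H](O[Si](C)(C)C(C)(C)C)c1ccc(OCc2ccccc2)c(OC)c1 | intermediate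
9 | (R,R)-head-to-tail diene ether with free C7'–OH | C=C(CO[C@@H](C(=C)C(=O)OC)c1ccc(OCc2ccccc2)c(OC)c1)[C@H](O)c1ccc(OCc2ccccc2)c(OC)c1 | intermediate
10 | methyl (3R)-3-[4-(benzyloxy)-3-methoxyphenyl]-3-{(3R)-3-[4-(benzyloxy)-3-methoxyphenyl]-3-hydroxy-2-oxopropoxy}-2-oxopropanoate | O=C(CO[C@@H](C(=O)C(=O)OC)c1ccc(OCc2ccccc2)c(OC)c1)[C@H](O)c1ccc(OCc2ccccc2)c(OC)c1 | intermediate
11 | methyl (2R,3S,4S)-2-[4-(benzyloxy)-3-methoxyphenyl]-4-{(R)-[4-(benzyloxy)-3-methoxyphenyl](hydroxy)methyl}-3,4-dihydroxytetrahydrofuran-3-carboxylate | COC(=O)[C@]1(O)[C@@H](c2ccc(OCc3ccccc3)c(OC)c2)OC[C@]1(O)[C@H](O)c1ccc(OCc2ccccc2)c(OC)c1 | intermediate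
12 | (3R,3aS,6R,6aS)-3,6-bis[4-(benzyloxy)-3-methoxyphenyl]-3a,6a-dihydroxytetrahydro-1H,3H-furo[3,4-c]furan-1-one | COc1cc([C@H]2OC(=O)[C@]3(O)[C@@H](c4ccc(OCc5ccccc5)c(OC)c4)OC[C@]23O)ccc1OCc1ccccc1 | intermediate
13 | (3R,3aS,6R,6aS)-3,6-bis[4-(benzyloxy)-3-methoxyphenyl]tetrahydro-1H,3H-furo[3,4-c]furan-1,3a,6a-triol, anomer mixture | COc1cc([C@H]2OC(O)[C@]3(O)[C@@H](c4ccc(OCc5ccccc5)c(OC)c4)OC[C@]23O)ccc1OCc1ccccc1 | intermediate
14 | (3R,3aS,6R,6aS)-3,6-bis[4-(benzyloxy)-3-methoxyphenyl]tetrahydro-1H,3H-furo[3,4-c]furan-3a,6a-diol | COc1cc([C@H]2OC[C@]3(O)[C@@H](c4ccc(OCc5ccccc5)c(OC)c4)OC[C@]23O)ccc1OCc1ccccc1 | intermediate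
15 | prinsepiol, (3R,3aS,6R,6aS)-3,6-bis(4-hydroxy-3-methoxyphenyl)tetrahydro-1H,3H-furo[3,4-c]furan-3a,6a-diol | COc1cc([C@H]2OC[C@]3(O)[C@@H](c4ccc(O)c(OC)c4)OC[C@]23O)ccc1O | target

Total step count: 11. Longest linear sequence: 11 steps (1 → 4 → 5 → 6 → 7 → 8 → 9 → 10 → 12 → 13 → 14 → 15; compound 4 enters twice).

**Steps most likely to fail**

**Step 8.**
- What may go wrong: reductive cleavage of the benzylic C7–O bond from the α-keto ester ketyl, or plain reduction of the keto ester, may outrun C–C coupling. Facial selectivity may also be lower than the two control elements suggest.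
- The fallback sets out from 1 and 7 and comes back at 14. It replaces the C8 carbonyl by a terminal alkyne, so that no ketyl stands next to the benzylic ether. The three events of step 8 are spread over known reactions.
- Enantioselective alkynylzinc addition of trimethylsilylacetylene to 1 (Et2Zn, Ti(OiPr)4, the BINOL enantiomer that delivers the drawn configuration) should give the silylated propargylic alcohol F1.
- K2CO3/MeOH should give the terminal propargylic alcohol F2.
- NaH/TBAI alkylation of F2 with 7 should give the enyne ether F3.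
- Ozonolysis, selective for the alkene over the alkyne, should give the alkynyl ketone F4.
- SmI2/HMPA/t-BuOH ketyl–alkyne 5-exo-dig cyclisation should give the methylene tetrahydrofuranol F5, with the bulky side chain trans to the C7 aryl group.
- VO(acac)2/t-BuOOH epoxidation directed by the tertiary OH should give the spiro-epoxide F6, with its oxygen cis to that OH.
- TBAF should give the epoxy diol F7.
- PPTS-catalysed opening of the epoxide at its CH2 terminus by the C7'–OH should close the second ring to 14.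

**Step 5.**
- What may go wrong: slow O-alkylation of a hindered, weakly nucleophilic carbinol, and silver-assisted ionisation of the electron-rich benzylic alcohol with loss of configuration.
- The fallback sets out from 6 and 4 and comes back at 8. It changes from SN2 alkylation to π-allyl chemistry.
- Acetylation of 6 (Ac2O, pyridine) should give the allylic acetate F8.
- A Pd(0)/bulky biarylphosphine catalyst ionises F8 to a π-allyl complex with two equivalent CH2 termini.
- The zinc alkoxide of 4 (Et2Zn, 0.5 equiv, THF, rt) should attack this complex to give 8 with C7 untouched.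

**Step 1.**
- What may go wrong: low conversion, because the electron-rich aldehyde is a poor acceptor at −55 °C, and erosion of the enantiomeric purity on long reaction times.
- The fallback sets out from 1 and comes back at 4. It changes from asymmetric catalysis to resolution.
- A DABCO-promoted Morita–Baylis–Hillman reaction of 1 with methyl acrylate at rt should give the racemic adduct F9.
- Lipase-catalysed acylation (Pseudomonas cepacia lipase, vinyl acetate, MTBE) should convert the S enantiomer into the acetate F10. This follows the empirical size rule with the aryl group as the large substituent.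
- (R)-4 should remain unreacted and is separated by chromatography.

**Further compounds**
F1 | step 8 | (R)-1-[4-(benzyloxy)-3-methoxyphenyl]-3-(trimethylsilyl)prop-2-yn-1-ol | C[Si](C)(C)C#C[C@H](O)c1ccc(OCc2ccccc2)c(OC)c1
F2 | step 8 | (S)-1-[4-(benzyloxy)-3-methoxyphenyl]prop-2-yn-1-ol | C#C[C@H](O)c1ccc(OCc2ccccc2)c(OC)c1
F3 | step 8 | enyne ether from F2 and 7 (C7 S by name with the same spatial arrangement as in 8, C7' R) | C=C(CO[C@@H](C#C)c1ccc(OCc2ccccc2)c(OC)c1)[C@H](O[Si](C)(C)C(C)(C)C)c1ccc(OCc2ccccc2)c(OC)c1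
F4 | step 8 | alkynyl ketone, (R)-1-aryl-1-(TBSO)-3-{[(S)-1-arylprop-2-yn-1-yl]oxy}propan-2-one | O=C(CO[C@@H](C#C)c1ccc(OCc2ccccc2)c(OC)c1)[C@H](O[Si](C)(C)C(C)(C)C)c1ccc(OCc2ccccc2)c(OC)c1
F5 | step 8 | (3S,5R)-5-aryl-3-[(R)-aryl(TBSO)methyl]-4-methylidenetetrahydrofuran-3-ol | C=C1[C@@H](c2ccc(OCc3ccccc3)c(OC)c2)OC[C@]1(O)[C@H](O[Si](C)(C)C(C)(C)C)c1ccc(OCc2ccccc2)c(OC)c1
F6 | step 8 | spiro-epoxide of F5 (1,5-dioxaspiro[2.4]heptane, epoxide oxygen cis to the tertiary OH, stereocentres as in 14) | C1O[C@]12[C@@H](c3ccc(OCc4ccccc4)c(OC)c3)OC[C@]2(O)[C@H](O[Si](C)(C)C(C)(C)C)c1ccc(OCc2ccccc2)c(OC)c1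
F7 | step 8 | desilylated epoxy diol from F6 | C1O[C@]12[C@@H](c3ccc(OCc4ccccc4)c(OC)c3)OC[C@]2(O)[C@H](O)c1ccc(OCc2ccccc2)c(OC)c1
F8 | step 5 | (R)-2-{[4-(benzyloxy)-3-methoxyphenyl][(tert-butyldimethylsilyl)oxy]methyl}prop-2-en-1-yl acetate | C=C(COC(C)=O)[C@H](O[Si](C)(C)C(C)(C)C)c1ccc(OCc2ccccc2)c(OC)c1
F9 | step 1 | racemic methyl 2-{[4-(benzyloxy)-3-methoxyphenyl](hydroxy)methyl}prop-2-enoate | C=C(C(=O)OC)C(O)c1ccc(OCc2ccccc2)c(OC)c1
F10 | step 1 | methyl (S)-2-{acetoxy[4-(benzyloxy)-3-methoxyphenyl]methyl}prop-2-enoate | C=C(C(=O)OC)[C@@H](OC(C)=O)c1ccc(OCc2ccccc2)c(OC)c1
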